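Reading the enzyme charge as the rate is the pitfall here: the impurity can take enzyme out of its working round.

| setting | Tuesday's | Thursday's | Friday's | flask |
|---|---|---|---|---|
| substrate | 0.10 M | 0.10 M | 0.10 M | 0.10 M |
| enzyme | 4.0 × 10⁻⁴ mol% | 8.9 × 10⁻⁴ mol% | 5.9 × 10⁻⁴ mol% | 5.9 × 10⁻⁴ mol% |
| impurity | 0.16 µM | 0.16 µM | 0.24 µM | 0.16 µM |
| remark | run made earlier | run made earlier | run made earlier |  |

| run | time / h | target / % |
|---|---|---|
| Tuesday's | 4.00 | 22.9 |
| Tuesday's | 8.00 | 42.1 |
| Tuesday's | 12.0 | 64.0 |
| Tuesday's | 15.0 | 75.8 |
| Thursday's | 2.00 | 31.1 |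
| Thursday's | 6.00 | 86.6 |
| Thursday's | 10.0 | 95.2 |
| Thursday's | 15.0 | 94.6 |
| Friday's | 1.33 | 11.5 |
| Friday's | 3.00 | 24.3 |
| Friday's | 6.00 | 46.8 |
| Friday's | 15.0 | 88.0 |

(readings scatter by 1 percentage point)

* factor on the rate of making target when 50% of the substrate are converted if enzyme is charged twice over
* factor on the rate when 50% of the substrate are converted if enzyme is charged at 1.2 × 10⁻⁴ mol% instead

- the numbers in the tables scatter by 1 percentage point (one standard deviation)
- steps that have been proposed: substrate + enzyme -> target + enzyme; enzyme + impurity -> spent catalyst; substrate -> uncatalysed product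

The bench rule says that the rate follows the enzyme charged. Take the first reading of a run over its time as the early rate. Thursday's early rate is then 2.72 times Tuesday's, which is more than the charge ratio of 2.22. If the impurity removes enzyme one for one, the ratio of what remains is 3.04, and the reading lies between the two.

My own reckoning freezes the working enzyme at the charge minus the impurity. The flask holds 0.590 µM of enzyme against 0.16 µM of impurity, so the impurity is the limiting reagent of the poisoning step. One minus [impurity]/[enzyme] at the charge gives 72.9% for the flask, the survivor share. At equal conversion, doubling the flask's charge then gives a factor of 2.37.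

The border of this reckoning lies where [impurity]/[enzyme] at the charge reaches one. That ratio is 0.271 in the flask but 1.33 at the charge of 1.2 × 10⁻⁴ mol%. There the survivor share reads −33.3%, which is no amount at all, so my reckoning gives no factor for that charge.

The forecast gives 2.35 for the doubled charge and 0 for the small one, where “essentially no active enzyme survives”.

The simulation gives 2.37 and 1.34 × 10⁻⁵.

    substrate + enzyme → target + enzyme, rate k1*[substrate]*[enzyme]/(1 + ([substrate]/Km1) + ([substrate]/Ksi1)^2) (16.0 mM, 0.0510 M, k = 2.20 × 10⁶ L mol⁻¹ h⁻¹)
    enzyme + impurity → spent catalyst (k = 6.30 × 10⁶ L mol⁻¹ h⁻¹)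
    substrate → uncatalysed product (k = 0.0190 h⁻¹)

In the flask, each enzyme meets the impurity as charged at 1.0 h⁻¹, a time of 1.000 h, which is shorter than the 4.91 h by which half of the turnover to target up to 20.0 h is done. At 50% conversion in the flask, enzyme is 72.9% of the catalyst, against a survivor share of 72.9%, and spent catalyst is 27.1%. With 1.2 × 10⁻⁴ mol%, where the survivor share read −33.3%, spent catalyst is >99.9% of the catalyst at the same conversion.

(All runs are simulated for an exercise; noise was put on by code.)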